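0.700 equiv of reagent is the number to hold on to in this flask.

| setting | Friday's | Monday's | flask |
|---|---|---|---|
| solid substrate | 0.055 M | 0.055 M | 0.055 M |
| reagent | 0.70 equiv | 0.70 equiv | 0.700 equiv |
| initiator | 1.4 mol% | 2.2 mol% | 1 mol% |
| remark | run made earlier | run made earlier |  |
| time |  |  | 10 d |

| run | time / d | product / % | starting material / % |
|---|---|---|---|
| Friday's | 1.25 | 13 | 22 |
| Friday's | 2.50 | 41 | 32 |
| Friday's | 3.00 | 52 | 31 |
| Friday's | 5.00 | 71 | 29 |
| Friday's | 6.00 | 67 | 28 |
| Friday's | 8.00 | 72 | 32 |
| Monday's | 0.625 | 7 | 13 |
| Monday's | 1.04 | 10 | 21 |
| Monday's | 1.67 | 27 | 22 |
| Monday's | 2.50 | 47 | 26 |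
| Monday's | 3.00 | 59 | 25 |
| Monday's | 5.00 | 70 | 31 |
| Monday's | 8.00 | 71 | 29 |

(scatter of a reading: 2 percentage points)

- solid substrate is a solid; its amount is given per volume of the solution
- at the start none of the solid substrate is in solution
- starting material is what solid substrate becomes in solution
- starting material means what is dissolved; the solid is not counted in it

- north: doubling the amount of reagent, all else as stated
- north-east: doubling the solubility of the solid substrate, all else as stated
- south: doubling the dissolution coefficient of the solid substrate, all else as stated

- the product standing at 10 d, as a percentage of the solid substrate charged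
- concentration of starting material in solution at 5.0 d, in percent of saturation
- the change that raises the amount of product at 10 d, in percent of the solid substrate charged most ("none" if none brings more than 2 percentage points) (north / north-east / south / none)
- amount of product at 10 d, in percent of the solid substrate charged, after north-east

Read those equivalents as a percentage of the solid substrate charged, and you have the reagent ceiling, the product allowed if each product takes one reagent: 70.0%. The late readings of both runs level out near it, so reagent looks like the limiting reagent.

Now climb the clocks. First comes dissolving. In Friday's run, product plus starting material reach 73.0% at 2.50 d, and Monday's run has the same sum with more initiator. So I read about 0.292 d⁻¹ of the charge entering solution, and, if that rate holds, the whole charge needs about 3.42 d.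

Next comes product. Friday's readings give a loose first-order constant on c(starting material) of 0.710 d⁻¹. I scale it by the square root of initiator, which gives 0.600 d⁻¹ for this flask.

The remainder is 30.0%. At that c(starting material), I reckon this flask crosses to the ceiling in about 3.89 d, later than my dissolving time and earlier than 10 d. By this reckoning, control passes from rate to reagent there. I therefore expect 70.0% of product and 30.0% of starting material at 5.0 d. More solubility or faster dissolving leaves the ceiling where it is, while north lifts it. Saturation is my weak number: the nearly straight rise puts it above the remainder, and no closer.

The forecast says 70%, sat 30%, north, and 70% after north-east: “Product plateaus at 70% in both runs, which matches the 0.70 equiv of reagent, so reagent is limiting.”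

The flask gives 70.0%, sat 36.6%, north with 29 percentage points gained, and 70.0% after north-east.

    starting material + initiating radical → capped initiator + first chain carrier (k = 3.08 × 10⁵ L mol⁻¹ s⁻¹)
    solid substrate ⇌ starting material, rate k2*(cs2 - [starting material]) while solid is left; crystals form when [starting material] > cs2 (solubility = 45.0 mM, k = 0.0191 h⁻¹)
    reagent + first chain carrier → product + second chain carrier (k = 4.28 × 10⁵ L mol⁻¹ s⁻¹)
    starting material + second chain carrier → by-product + first chain carrier (k = 2.79 × 10⁷ L mol⁻¹ h⁻¹)
    first chain carrier → ended carrier (k = 2700 h⁻¹)
    2 second chain carrier → ended chains (k = 2.30 × 10⁸ L mol⁻¹ s⁻¹)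
    initiator → 2 initiating radical (k = 0.00148 h⁻¹)

The two part on sat. In this flask the remainder stands as reckoned, 29.9% at 5.00 d, but saturation is 45 mM, or 81.8% of the charge. Half the product-making turnover of this flask is done by 2.45 d, earlier than 10 d, and at 5.00 d reagent stands at 0% with product at 70.0%, against a ceiling of 70.0%. For the same flask with 0.280 equiv of reagent, the ceiling reads 28.0% and the remainder 72.0%. That neighbour flask ends with 28.0% product and 71.5% starting material.

The runs are calculated for substances that don't exist, and the scatter is random.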